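**Plan**

1. Retrosynthesis: (a) C8–C27 and C14–O, the two bonds that make the oxygen-bridged seven-membered ring C, are cut back to an 8β,26-epoxide and a C14(27) methylene; (b) C9–C11 is cut to give two decalins (aldol); (c) in each decalin the ring-fusion bond and its neighbour (C17–C18 and C15–C16 for rings D/E; C5–C10 and C6–C7 for rings A/B) are cut back to one acyclic keto-aldehyde.
2. Feature that allows (c): in ring D the ether carbon C14 lies 1,3 to the methyl-bearing quaternary C18, so ring D, taken as its C14 ketone, is the cyclohexenone of a 1,5-keto-aldehyde. The aldehyde α-carbon C17 adds to the enone carbon C18 and closes ring E; the ketone methyl C15 then condenses with the aldehyde carbon C16 and closes ring D. Rings A/B are the same bicycle, so one bicyclization feeds both halves.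
3. Forward: pent-4-yn-1-ol → chain 10 → decalin enone 13 (ring E, then ring D). Enone 13 is used as such for rings A/B; after adding C12/C11, the C27 methylene and inverting C21 it becomes aldehyde 22 for rings D/E. Aldol union, copper hydride reduction and a C26 spiro-epoxide follow; BF3 then closes ring C and the tetrahydrofuran bridge; the C3 ketone and 21-OH are unmasked last.
4. Stereochemistry: one reagent-controlled carbinol (step 3) relays through a chair Michael transition state to C17/C18 (and C5/C10). It is then reset to the axial 21β-OH by K[HB(s-Bu)3] in one half and oxidised to the C3 ketone in the other. C13 and C9 come from equilibration or protonation anti to the angular methyl, C8 from anti opening of the β-epoxide, C14 from the bicyclic constraint.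

Key step: step 7

Remark: the target is read as 21β-hydroxy-14β,26-epoxyserratan-3-one (axial ring-E hydroxyl). Decalins are described with terpenoid locants C1–C10 (C3 oxygen, C4 gem-dimethyl, C8 carbonyl or methylene, C9 side chain, C10 angular methyl = β); joined halves use onocerane/serratane numbering, in which the local 3α of the ring D/E half becomes 21β.

**Route**

Step 1
Reactants: 1 pent-4-yn-1-ol
Product: 3 (4E)-5-iodo-4-methylpent-4-en-1-ol, via alkenylalane 2 (not isolated)
Conditions: Me3Al (3 equiv), Cp2ZrCl2 (0.25 equiv), CH2Cl2, 0 → 23 °C; then I2, THF, −30 → 0 °C; aq. work-up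
Reagents that add atoms: trimethylaluminium C[Al](C)C; iodine II
Why: Zirconium-catalysed syn-carboalumination (Negishi) puts the methyl on the internal alkyne carbon and iodinolysis of the C–Al bond proceeds with retention, which fixes the E trisubstituted alkene.

Step 2
Reactants: 3 (4E)-5-iodo-4-methylpent-4-en-1-ol
Product: 4 (4E)-5-iodo-4-methylpent-4-enal
Conditions: Dess–Martin periodinane, CH2Cl2, 23 °C
Reagents that add atoms: none
Why: Dess–Martin oxidation of a primary alcohol stops at the aldehyde and leaves the vinyl iodide untouched.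

Step 3
Reactants: 4 (4E)-5-iodo-4-methylpent-4-enal
Product: 6 (4S,6E)-7-iodo-3,3,6-trimethylhepta-1,6-dien-4-ol, via borinate 5 (not isolated)
Conditions: (+)-Ipc2BH [from (−)-α-pinene], 3-methylbuta-1,2-diene, THF, −25 °C; then 4, Et2O, −78 °C; NaOH, H2O2, 0 → 23 °C
Reagents that add atoms: 3-methylbuta-1,2-diene CC(C)=C=C
Why: Brown-type γ-selective prenylboration through a closed chair transition state gives the reverse-prenyl (gem-dimethyl) homoallylic alcohol, and the isopinocampheyl groups from (−)-α-pinene should direct attack to the aldehyde face that gives the 4S carbinol.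

Step 4
Reactants: 6 (4S,6E)-7-iodo-3,3,6-trimethylhepta-1,6-dien-4-ol
Product: 7 (4S,6E)-4-benzyloxy-7-iodo-3,3,6-trimethylhepta-1,6-diene
Conditions: NaH, BnBr, Bu4NI (cat.), DMF, 0 → 23 °C
Reagents that add atoms: benzyl bromide BrCc1ccccc1
Why: Williamson etherification masks the carbinol that later relays chirality; the benzyl ether survives bases, hydrides and Lewis acids and is removable by hydrogenolysis.

Step 5
Reactants: 7 (4S,6E)-4-benzyloxy-7-iodo-3,3,6-trimethylhepta-1,6-diene
Product: 9 (3E,7S)-7-benzyloxy-4,8,8-trimethyldeca-3,9-dien-2-one, via alkenyllithium 8 (not isolated)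
Conditions: t-BuLi (2.1 equiv), Et2O, −78 °C; MeC(O)N(OMe)Me, −78 → 0 °C; 1 M HCl
Reagents that add atoms: N-methoxy-N-methylacetamide CC(=O)N(C)OC
Why: Iodine–lithium exchange keeps the alkene geometry and acylation by the N-methoxy-N-methylamide (stable chelated adduct, no over-addition) gives the E methyl enone without a palladium step that could trigger a Heck closure onto the vinyl group.

Step 6
Reactants: 9 (3E,7S)-7-benzyloxy-4,8,8-trimethyldeca-3,9-dien-2-one
Product: 10 (4S,7E)-4-benzyloxy-3,3,7-trimethyl-9-oxodec-7-enal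
Conditions: PdCl2(PhCN)2 (10 mol %), CuCl2·2H2O (10 mol %), AgNO2 (5 mol %), O2 (1 atm), t-BuOH/MeNO2 15:1, 23 °C
Reagents that add atoms: dioxygen O=O
Why: Nitrite-modified Wacker oxidation should give the anti-Markovnikov aldehyde because the allylic quaternary carbon and the homoallylic ether disfavour attack at the internal carbon, while the electron-poor trisubstituted enone alkene is inert.

Step 7
Reactants: 10 (4S,7E)-4-benzyloxy-3,3,7-trimethyl-9-oxodec-7-enal
Product: 13 3β-benzyloxy-4,4,10β-trimethyl-5α-decal-6-en-8-one, via Michael adduct 11 (not isolated), via ketol 12 (not isolated)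
Conditions: pyrrolidine (0.5 equiv), AcOH (0.5 equiv), toluene (0.02 M), 23 → 80 °C
Reagents that add atoms: none
Why: Pyrrolidine converts the aldehyde into its enamine, whose carbon C2 adds 6-exo-trig to the enone β-carbon C7 (C17–C18 of the future D/E half, C5–C10 of the A/B half) and closes ring E to give keto-aldehyde 11; the methyl ketone C10 of 11 then adds to the aldehyde C1 in a 6-(enolendo)-exo-trig aldol (C15–C16, or C6–C7) and ketol 12 dehydrates, closing ring D as the enone. The closest known reaction type is the amine-mediated intramolecular Michael addition of an aldehyde to an enone followed by aldol condensation (Robinson-type annulation of a 1,5-keto-aldehyde). The new quaternary carbon is set relative to the benzyloxy carbinol by a chair transition state with the benzyloxy group and the enone arm equatorial and the small methyl axial; the ring-fusion C–H is set under thermodynamic control (enolisable aldehyde α-carbon, later γ-carbon of the enone) and should end trans to the angular methyl. Because the Michael step is reversible and the dehydration is not, the adduct that can close to the unstrained trans-decalin is drained to product. The step needs enamine formation at the aldehyde only, which the unreactive β,β-disubstituted methyl ketone secures, and a single aldol mode, which is secured because every other enol/carbonyl pairing would give a four-membered ring.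

Step 8
Reactants: 13 3β-benzyloxy-4,4,10β-trimethyl-5α-decal-6-en-8-one
Product: 15 methyl 2-(3β-benzyloxy-4,4,10β-trimethyl-8-oxo-5α-decal-6-en-9α-yl)acetate, via sodium dienolate 14 (not isolated)
Conditions: NaN(SiMe3)2, THF, −78 °C; BrCH2CO2Me, −78 → −20 °C
Reagents that add atoms: methyl bromoacetate COC(=O)CBr
Why: Kinetic α′-deprotonation by the hindered amide base gives the cross-conjugated sodium dienolate (the γ-hydrogen is a hindered ring-fusion methine), whose higher reactivity compared with a lithium enolate suits C-alkylation at this neopentyl-type carbon by the reactive α-bromo ester, anti to the angular methyl (9α, axial); this centre is corrected in step 9.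

Step 9
Reactants: 15 methyl 2-(3β-benzyloxy-4,4,10β-trimethyl-8-oxo-5α-decal-6-en-9α-yl)acetate
Product: 17 methyl 2-(3β-hydroxy-4,4,10β-trimethyl-8-oxo-5α-decalin-9β-yl)acetate, via 9-epimer 16 (not isolated)
Conditions: H2 (1 atm), Pd/C, MeOH/EtOAc, 23 °C; filter; NaOMe (0.2 equiv), MeOH, 23 °C
Reagents that add atoms: none
Why: Heterogeneous hydrogenation saturates the enone alkene and hydrogenolyses the benzyl ether, and methoxide equilibration of the ketone α-centre should place the side chain equatorial (9β, 9α-H).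

Step 10
Reactants: 17 methyl 2-(3β-hydroxy-4,4,10β-trimethyl-8-oxo-5α-decalin-9β-yl)acetate
Product: 18 methyl 2-(3β-hydroxy-4,4,10β-trimethyl-8-methylene-5α-decalin-9β-yl)acetate
Conditions: Ph3PCH3Br, KOt-Bu (excess), toluene/THF, 23 → 60 °C
Reagents that add atoms: methyltriphenylphosphonium bromide C[P+](c1ccccc1)(c1ccccc1)c1ccccc1.[Br-]
Why: Wittig methylenation converts the ring ketone into the exocyclic methylene (the future C27) while the ester is not attacked by the non-stabilised ylide and the α-centre stays in its thermodynamic configuration.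

Step 11
Reactants: 18 methyl 2-(3β-hydroxy-4,4,10β-trimethyl-8-methylene-5α-decalin-9β-yl)acetate
Product: 19 methyl 2-(4,4,10β-trimethyl-8-methylene-3-oxo-5α-decalin-9β-yl)acetate
Conditions: Dess–Martin periodinane, CH2Cl2, 23 °C
Reagents that add atoms: none
Why: Dess–Martin oxidation gives the hindered 4,4-dimethyl-3-ketone and so erases the relay stereocentre, which is needed in the opposite (axial) configuration.

Step 12
Reactants: 19 methyl 2-(4,4,10β-trimethyl-8-methylene-3-oxo-5α-decalin-9β-yl)acetate
Product: 20 methyl 2-(3α-hydroxy-4,4,10β-trimethyl-8-methylene-5α-decalin-9β-yl)acetate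
Conditions: K[HB(s-Bu)3], THF, −78 °C; H2O
Reagents that add atoms: none
Why: The bulky trialkylborohydride attacks the neopentyl ketone along the equatorial trajectory and should give the axial 3α-alcohol (the future 21β-OH); ester and alkene are untouched at −78 °C.

Step 13
Reactants: 20 methyl 2-(3α-hydroxy-4,4,10β-trimethyl-8-methylene-5α-decalin-9β-yl)acetate
Product: 21 methyl 2-[3α-(tert-butyldimethylsilyloxy)-4,4,10β-trimethyl-8-methylene-5α-decalin-9β-yl]acetate
Conditions: t-BuMe2SiOTf, 2,6-lutidine, CH2Cl2, 0 °C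
Reagents that add atoms: tert-butyldimethylsilyl trifluoromethanesulfonate CC(C)(C)[Si](C)(C)OS(=O)(=O)C(F)(F)F
Why: The silyl triflate silylates the hindered axial alcohol, and the silyl ether is orthogonal to the benzyl ether carried by the other half.

Step 14
Reactants: 21 methyl 2-[3α-(tert-butyldimethylsilyloxy)-4,4,10β-trimethyl-8-methylene-5α-decalin-9β-yl]acetate
Product: 22 2-[3α-(tert-butyldimethylsilyloxy)-4,4,10β-trimethyl-8-methylene-5α-decalin-9β-yl]acetaldehyde
Conditions: i-Bu2AlH (1.1 equiv), toluene, −78 °C; aq. potassium sodium tartrate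
Reagents that add atoms: none
Why: Low-temperature reduction of the methyl ester stops at the tetrahedral aluminium acetal, which releases the aldehyde on work-up.

Step 15
Reactants: 13 3β-benzyloxy-4,4,10β-trimethyl-5α-decal-6-en-8-one; 22 2-[3α-(tert-butyldimethylsilyloxy)-4,4,10β-trimethyl-8-methylene-5α-decalin-9β-yl]acetaldehyde
Product: 26 3β-benzyloxy-21β-(tert-butyldimethylsilyloxy)-26-noronocera-6,9(11),14(27)-trien-8-one, via lithium dienolate 23 (not isolated), via lithium aldolate 24 (not isolated), via mesylate 25 (not isolated)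
Conditions: 13, LiN(i-Pr)2, THF, −78 °C; 22, −78 °C; MsCl (excess), −78 → 0 °C; DBU, 0 → 23 °C
Reagents that add atoms: none
Why: Directed aldol addition of the kinetic α′ lithium dienolate of 13 (the tightly bound lithium aldolate resists retro-aldol) to aldehyde 22 joins the halves at C9–C11, and mesylation followed by E1cB elimination gives the exocyclic enone, which removes the two unselective aldol centres.

Step 16
Reactants: 26 3β-benzyloxy-21β-(tert-butyldimethylsilyloxy)-26-noronocera-6,9(11),14(27)-trien-8-one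
Product: 27 3β-benzyloxy-21β-(tert-butyldimethylsilyloxy)-26-noronocer-14(27)-en-8-one
Conditions: [(Ph3P)CuH]6 (0.5 equiv), H2O (5 equiv), benzene, 23 °C
Reagents that add atoms: none
Why: Copper hydride adds in conjugate fashion to both alkenes of the cross-conjugated dienone and not to the isolated 1,1-disubstituted alkene, and protonation of the C9 enolate anti to the angular methyl gives the equatorial side chain (9α-H), which is also the thermodynamic epimer.

Step 17
Reactants: 27 3β-benzyloxy-21β-(tert-butyldimethylsilyloxy)-26-noronocer-14(27)-en-8-one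
Product: 28 3β-benzyloxy-21β-(tert-butyldimethylsilyloxy)-8β,26-epoxyonocer-14(27)-ene
Conditions: Me3SI, n-BuLi, THF, −10 → 23 °C
Reagents that add atoms: trimethylsulfonium iodide C[S+](C)C.[I-]
Why: Corey–Chaykovsky epoxidation adds C26; the ylide carbon should attack the C8 ketone along the equatorial α trajectory because the axial β face is blocked by the C10 methyl, so the oxygen ends axial (β).

Step 18
Reactants: 28 3β-benzyloxy-21β-(tert-butyldimethylsilyloxy)-8β,26-epoxyonocer-14(27)-ene
Product: 29 3β-benzyloxy-21β-(tert-butyldimethylsilyloxy)-14β,26-epoxyserratane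
Conditions: BF3·OEt2 (0.3 equiv), CH2Cl2, −78 → −40 °C
Reagents that add atoms: none
Why: The Lewis acid opens the spiro-epoxide at tertiary C8, the C14(27) methylene attacks C8 from the α face anti to the leaving oxygen (7-endo closure of ring C, leaving C26 β), and the boron-bound C26 alkoxide captures the tertiary C14 cation (5-exo) to form the tetrahydrofuran bridge, whose cis-bridged bicyclo[4.2.1] geometry fixes C14 (an epoxide-initiated cation–olefin cyclisation with oxygen termination, related to the acid-induced closure of onocerane dienes to serratenes).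

Step 19
Reactants: 29 3β-benzyloxy-21β-(tert-butyldimethylsilyloxy)-14β,26-epoxyserratane
Product: 30 21β-(tert-butyldimethylsilyloxy)-14β,26-epoxyserratan-3β-ol
Conditions: H2 (1 atm), Pd/C, EtOAc/EtOH, 23 °C
Reagents that add atoms: none
Why: Hydrogenolysis removes the benzyl ether; the pentacycle holds no alkene and the silyl ether is stable to these conditions.

Step 20
Reactants: 30 21β-(tert-butyldimethylsilyloxy)-14β,26-epoxyserratan-3β-ol
Product: 31 21β-(tert-butyldimethylsilyloxy)-14β,26-epoxyserratan-3-one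
Conditions: Dess–Martin periodinane, CH2Cl2, 23 °C
Reagents that add atoms: none
Why: Dess–Martin oxidation gives the C3 ketone while the 21-hydroxyl is still silylated, which is what distinguishes the two nearly identical halves.

Step 21
Reactants: 31 21β-(tert-butyldimethylsilyloxy)-14β,26-epoxyserratan-3-one
Product: 32 21β-hydroxy-14β,26-epoxyserratan-3-one (CNP0211850.1)
Conditions: HF (aq. 48%), MeCN/CH2Cl2, 23 °C
Reagents that add atoms: none
Why: Fluoride-driven desilylation frees the axial 21β-alcohol without touching the ketone or the tertiary ether bridge.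

**Compound list**

1 | pent-4-yn-1-ol | C#CCCCO | starting material
2 | alkenylalane: dimethyl[(1E)-5-(dimethylalumanyloxy)-2-methylpent-1-en-1-yl]alumane | C/C(CCCO[Al](C)C)=C\[Al](C)C | intermediate
3 | (4E)-5-iodo-4-methylpent-4-en-1-ol | OCCC/C(C)=C/I | intermediate
4 | (4E)-5-iodo-4-methylpent-4-enal | O=CCC/C(C)=C/I | intermediate
5 | borinate: (4S,6E)-7-iodo-3,3,6-trimethylhepta-1,6-dien-4-yl diisopinocampheylborinate | C=CC(C)(C)[C@@H](OB([C@H]1C[C@H]2C[C@@H]([C@@H]1C)C2(C)C)[C@H]1C[C@H]2C[C@@H]([C@@H]1C)C2(C)C)CC/C(C)=C/I | intermediate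
6 | (4S,6E)-7-iodo-3,3,6-trimethylhepta-1,6-dien-4-ol | C=CC(C)(C)[C@@H](O)CC/C(C)=C/I | intermediate
7 | (4S,6E)-4-benzyloxy-7-iodo-3,3,6-trimethylhepta-1,6-diene | C=CC(C)(C)[C@@H](OCc1ccccc1)CC/C(C)=C/I | intermediate
8 | alkenyllithium: [(1E,5S)-5-benzyloxy-2,6,6-trimethylocta-1,7-dien-1-yl]lithium | C=CC(C)(C)[C@@H](OCc1ccccc1)CC/C(C)=C/[Li] | intermediate
9 | (3E,7S)-7-benzyloxy-4,8,8-trimethyldeca-3,9-dien-2-one | C=CC(C)(C)[C@@H](OCc1ccccc1)CC/C(C)=C/C(C)=O | intermediate
10 | (4S,7E)-4-benzyloxy-3,3,7-trimethyl-9-oxodec-7-enal | O=CCC(C)(C)[C@@H](OCc1ccccc1)CC/C(C)=C/C(C)=O | intermediate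
11 | Michael adduct: 5-benzyloxy-2,6,6-trimethyl-2-(2-oxopropyl)cyclohexane-1-carbaldehyde (formyl and benzyloxy equatorial, 2-methyl axial and cis to both) | O=C[C@H]1C(C)(C)[C@@H](OCc2ccccc2)CC[C@]1(C)CC(C)=O | intermediate
12 | ketol: 3β-benzyloxy-6-hydroxy-4,4,10β-trimethyl-5α-decalin-8-one (both C6 epimers) | O=C1CC(O)[C@H]2C(C)(C)[C@@H](OCc3ccccc3)CC[C@]2(C)C1 | intermediate
13 | 3β-benzyloxy-4,4,10β-trimethyl-5α-decal-6-en-8-one (trans-fused; benzyloxy equatorial, cis to the angular methyl) | O=C1C=C[C@H]2C(C)(C)[C@@H](OCc3ccccc3)CC[C@]2(C)C1 | intermediate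
14 | sodium dienolate of 13 (O–Na on C8; C8=C9 and C6=C7) | [Na]OC1C=C[C@H]2C(C)(C)[C@@H](OCc3ccccc3)CC[C@]2(C)C=1 | intermediate
15 | methyl 2-(3β-benzyloxy-4,4,10β-trimethyl-8-oxo-5α-decal-6-en-9α-yl)acetate (side chain axial, anti to the angular methyl) | O=C1C=C[C@H]2C(C)(C)[C@@H](OCc3ccccc3)CC[C@]2(C)[C@@H]1CC(=O)OC | intermediate
16 | 9-epimer: methyl 2-(3β-hydroxy-4,4,10β-trimethyl-8-oxo-5α-decalin-9α-yl)acetate | O=C1CC[C@H]2C(C)(C)[C@@H](O)CC[C@]2(C)[C@@H]1CC(=O)OC | intermediate
17 | methyl 2-(3β-hydroxy-4,4,10β-trimethyl-8-oxo-5α-decalin-9β-yl)acetate (9α-H, side chain equatorial) | O=C1CC[C@H]2C(C)(C)[C@@H](O)CC[C@]2(C)[C@H]1CC(=O)OC | intermediate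
18 | methyl 2-(3β-hydroxy-4,4,10β-trimethyl-8-methylene-5α-decalin-9β-yl)acetate | C=C1CC[C@H]2C(C)(C)[C@@H](O)CC[C@]2(C)[C@H]1CC(=O)OC | intermediate
19 | methyl 2-(4,4,10β-trimethyl-8-methylene-3-oxo-5α-decalin-9β-yl)acetate | C=C1CC[C@H]2C(C)(C)C(=O)CC[C@]2(C)[C@H]1CC(=O)OC | intermediate
20 | methyl 2-(3α-hydroxy-4,4,10β-trimethyl-8-methylene-5α-decalin-9β-yl)acetate (axial hydroxyl) | C=C1CC[C@H]2C(C)(C)[C@H](O)CC[C@]2(C)[C@H]1CC(=O)OC | intermediate
21 | methyl 2-[3α-(tert-butyldimethylsilyloxy)-4,4,10β-trimethyl-8-methylene-5α-decalin-9β-yl]acetate | C=C1CC[C@H]2C(C)(C)[C@H](O[Si](C)(C)C(C)(C)C)CC[C@]2(C)[C@H]1CC(=O)OC | intermediate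
22 | 2-[3α-(tert-butyldimethylsilyloxy)-4,4,10β-trimethyl-8-methylene-5α-decalin-9β-yl]acetaldehyde | C=C1CC[C@H]2C(C)(C)[C@H](O[Si](C)(C)C(C)(C)C)CC[C@]2(C)[C@H]1CC=O | intermediate
23 | lithium dienolate of 13 (O–Li on C8; C8=C9 and C6=C7) | [Li]OC1C=C[C@H]2C(C)(C)[C@@H](OCc3ccccc3)CC[C@]2(C)C=1 | intermediate
24 | lithium aldolate: lithium 3β-benzyloxy-21β-(tert-butyldimethylsilyloxy)-8-oxo-26-noronocera-6,14(27)-dien-11-olate (C9 and C11 epimers) | C=C1CC[C@H]2C(C)(C)[C@H](O[Si](C)(C)C(C)(C)C)CC[C@]2(C)[C@H]1CC(O[Li])C3C(=O)C=C[C@H]4C(C)(C)[C@@H](OCc5ccccc5)CC[C@]34C | intermediate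
25 | mesylate: 3β-benzyloxy-21β-(tert-butyldimethylsilyloxy)-8-oxo-26-noronocera-6,14(27)-dien-11-yl methanesulfonate (C9 and C11 epimers) | C=C1CC[C@H]2C(C)(C)[C@H](O[Si](C)(C)C(C)(C)C)CC[C@]2(C)[C@H]1CC(OS(C)(=O)=O)C3C(=O)C=C[C@H]4C(C)(C)[C@@H](OCc5ccccc5)CC[C@]34C | intermediate
26 | 3β-benzyloxy-21β-(tert-butyldimethylsilyloxy)-26-noronocera-6,9(11),14(27)-trien-8-one (geometry of the 9(11) alkene immaterial) | C=C1CC[C@H]2C(C)(C)[C@H](O[Si](C)(C)C(C)(C)C)CC[C@]2(C)[C@H]1CC=C3C(=O)C=C[C@H]4C(C)(C)[C@@H](OCc5ccccc5)CC[C@]34C | intermediate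
27 | 3β-benzyloxy-21β-(tert-butyldimethylsilyloxy)-26-noronocer-14(27)-en-8-one (9α-H, 13β-H) | C=C1CC[C@H]2C(C)(C)[C@H](O[Si](C)(C)C(C)(C)C)CC[C@]2(C)[C@H]1CC[C@H]3C(=O)CC[C@H]4C(C)(C)[C@@H](OCc5ccccc5)CC[C@]34C | intermediate
28 | 3β-benzyloxy-21β-(tert-butyldimethylsilyloxy)-8β,26-epoxyonocer-14(27)-ene (epoxide oxygen β, axial) | C=C1CC[C@H]2C(C)(C)[C@H](O[Si](C)(C)C(C)(C)C)CC[C@]2(C)[C@H]1CC[C@H]3[C@]6(CO6)CC[C@H]4C(C)(C)[C@@H](OCc5ccccc5)CC[C@]34C | intermediate
29 | 3β-benzyloxy-21β-(tert-butyldimethylsilyloxy)-14β,26-epoxyserratane | CC1(C)[C@@H](OCc6ccccc6)CC[C@@]2(C)[C@H]1CC[C@]13CO[C@@]4(CC[C@H]5C(C)(C)[C@H](O[Si](C)(C)C(C)(C)C)CC[C@]5(C)[C@H]4CC[C@@H]12)C3 | intermediate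
30 | 21β-(tert-butyldimethylsilyloxy)-14β,26-epoxyserratan-3β-ol | CC1(C)[C@@H](O)CC[C@@]2(C)[C@H]1CC[C@]13CO[C@@]4(CC[C@H]5C(C)(C)[C@H](O[Si](C)(C)C(C)(C)C)CC[C@]5(C)[C@H]4CC[C@@H]12)C3 | intermediate
31 | 21β-(tert-butyldimethylsilyloxy)-14β,26-epoxyserratan-3-one | CC1(C)C(=O)CC[C@@]2(C)[C@H]1CC[C@]13CO[C@@]4(CC[C@H]5C(C)(C)[C@H](O[Si](C)(C)C(C)(C)C)CC[C@]5(C)[C@H]4CC[C@@H]12)C3 | intermediate
32 | 21β-hydroxy-14β,26-epoxyserratan-3-one (CNP0211850.1) | CC1(C)C(=O)CC[C@@]2(C)[C@H]1CC[C@]13CO[C@@]4(CC[C@H]5C(C)(C)[C@H](O)CC[C@]5(C)[C@H]4CC[C@@H]12)C3 | target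

**Step count**

Total: 21 steps. Longest linear sequence: 21 steps (1 → 13 → 22 → 32); the second half of the skeleton enters as enone 13 in step 15 and needs no steps of its own.

**Steps most likely to fail**

Step 7. The enamine may add too slowly to the β,β-disubstituted enone at a centre flanked by two quaternary carbons. The relay from the benzyloxy carbinol may also discriminate the two chair transition states only moderately; the two products are separable diastereomers, and since this carbinol is later oxidised in both halves, either sense of relay can be served by choosing the carbinol enantiomer in step 3. The fallback forms the ring-fusion bond by a radical instead of an enamine. It sets out from 9: epoxidation of the terminal vinyl group (m-CPBA, CH2Cl2) gives (3E,7S)-7-benzyloxy-4,8-dimethyl-8-(oxiran-2-yl)non-3-en-2-one F1. Cp2TiCl (trivalent titanium, from Cp2TiCl2 and Zn, THF) opens the epoxide to the secondary β-titanoxy radical, which cyclises 6-exo onto the enone carbon and is reduced to the titanium enolate; work-up gives 1-[4-benzyloxy-2-(hydroxymethyl)-1,3,3-trimethylcyclohexyl]propan-2-one F2. Dess–Martin oxidation of F2 gives keto-aldehyde 11, and pyrrolidinium acetate then has only the aldol condensation left to do; the route is rejoined at 13.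

Step 18. A 1,2-hydride shift of the opened epoxide to the C8 aldehyde (Meinwald rearrangement) or proton loss to an allylic alcohol may outrun the slow seven-membered ring closure. The fallback separates the C–C and C–O bond formations and sets out from 28. Cp2TiCl (catalytic Cp2TiCl2, Mn, 2,4,6-collidine hydrochloride, THF) opens the epoxide to the tertiary C8 radical, which adds 7-endo to the C14(27) methylene; the C14 radical is trapped by titanium and loses a β-hydrogen, giving 3β-benzyloxy-21β-(tert-butyldimethylsilyloxy)serrat-14-en-26-ol F3 (double-bond isomers would converge). Catalytic TsOH in CH2Cl2 then adds the 26-hydroxyl across the alkene at tertiary C14 (Markovnikov hydroalkoxylation) and the route is rejoined at 29.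

Step 6. Turnover at the neopentyl-type vinyl group may be slow, with competing Markovnikov oxidation to the methyl ketone or alkene isomerisation chemistry at palladium. The fallback installs the aldehyde oxygen by hydroboration before the enone exists and sets out from 7. 9-BBN then NaOH/H2O2 gives (4S,6E)-4-benzyloxy-7-iodo-3,3,6-trimethylhept-6-en-1-ol F4. Nozaki–Hiyama–Kishi coupling of the vinyl iodide with acetaldehyde (CrCl2, NiCl2 cat., DMF) gives (4S,7E)-4-benzyloxy-3,3,7-trimethyldec-7-ene-1,9-diol F5. Dess–Martin oxidation of both hydroxyls gives keto-aldehyde 10, where the route is rejoined.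

**Further compounds**

F1 | step 7 | (3E,7S)-7-benzyloxy-4,8-dimethyl-8-(oxiran-2-yl)non-3-en-2-one (both oxirane epimers) | C1(CO1)C(C)(C)[C@@H](OCc2ccccc2)CC/C(C)=C/C(C)=O
F2 | step 7 | 1-[4-benzyloxy-2-(hydroxymethyl)-1,3,3-trimethylcyclohexyl]propan-2-one (hydroxymethyl and benzyloxy equatorial, 1-methyl axial) | OC[C@H]1C(C)(C)[C@@H](OCc2ccccc2)CC[C@]1(C)CC(C)=O
F3 | step 18 | 3β-benzyloxy-21β-(tert-butyldimethylsilyloxy)serrat-14-en-26-ol | CC1(C)[C@@H](OCc6ccccc6)CC[C@@]2(C)[C@H]1CC[C@@]1(CO)CC4=CC[C@H]5C(C)(C)[C@H](O[Si](C)(C)C(C)(C)C)CC[C@]5(C)[C@H]4CC[C@@H]12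
F4 | step 6 | (4S,6E)-4-benzyloxy-7-iodo-3,3,6-trimethylhept-6-en-1-ol | OCCC(C)(C)[C@@H](OCc1ccccc1)CC/C(C)=C/I
F5 | step 6 | (4S,7E)-4-benzyloxy-3,3,7-trimethyldec-7-ene-1,9-diol (both C9 epimers) | OCCC(C)(C)[C@@H](OCc1ccccc1)CC/C(C)=C/C(C)O
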